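**Retrosynthetic overview**
1. The furan, the only ring, is formed last. Both of its C–O bonds are made in that step: O–C5 by a 1,3-hydroxyl shift and O–C2 by 5-exo-dig attack of the hydroxyl on the alkyne.
2. The cyclisation substrate, (Z)-enynol 7, comes in the same flask from the tertiary 1-en-4-yn-3-ol 6.
3. 6 comes from the acetylide of tetradec-13-ynoic acid 3 and (E)-non-3-en-2-one 4 (C14–C15 bond; the enone supplies the ring oxygen, the 3-methyl and the pentyl group).
4. 3 comes from 12-bromododecanoic acid 1 and lithium acetylide 2 (C12–C13 bond).

Assumption: the target has no stereocentre and no stereogenic double bond, so the achiral compound itself is the required single stereoisomer. Compounds 1, 2 and 4 are taken as catalogue chemicals.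

**Step 1**
Reactants: 1 12-bromododecanoic acid; 2 lithium acetylide–ethylenediamine complex
Product: 3 tetradec-13-ynoic acid
Conditions: 2 (3.5 equiv), DMSO, 10 °C → rt, 4 h; then 1 M HCl, 0 °C
Reagents that add atoms: none
Why: SN2 alkylation of an acetylide, in which the first equivalent of 2 deprotonates the acid and the excess displaces the unhindered primary bromide in DMSO, the standard entry to ω-alkynoic acids.

**Step 2**
Reactants: 3 tetradec-13-ynoic acid; 4 (E)-non-3-en-2-one
Product: 6 (E)-15-hydroxy-15-methyldocos-16-en-13-ynoic acid, via dilithio tetradecynoate 5 (not isolated)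
Conditions: n-BuLi (2.05 equiv), THF, −78 → −20 °C; then 4 (1.1 equiv), −78 → −20 °C; cold 0.5 M HCl to pH 4
Reagents that add atoms: none
Why: Carbonyl alkynylation (1,2-addition of a lithium acetylide to an enone), in which the hard acetylide carbon of 5 attacks the ketone carbon and not the β-position while the lithium carboxylate stays inert at low temperature; the new tertiary carbinol centre forms racemic, which does not matter because it is erased in step 3.

**Step 3**
Reactants: 6 (E)-15-hydroxy-15-methyldocos-16-en-13-ynoic acid
Product: 10 13-(3-methyl-5-pentylfuran-2-yl)tridecanoic acid, via Z-enynol 7 (not isolated), via E-enynol 8 (not isolated), via alkylidenedihydrofuran 9 (not isolated)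
Conditions: Ph3SiOReO3 (5 mol%), dry CH2Cl2, −40 → 0 °C, 30 min; then (Ph3P)AuNTf2 (2 mol%), 0 °C → rt, 2 h
Reagents that add atoms: none
Why: Proposed new method: a one-flask Re(VII)/Au(I) relay in which the rhenium oxo catalyst converts 6 into its perrhenate ester and moves the oxygen from C15 to C17 by a chair-like [3,3] shift, giving the conjugated secondary enynols 7 and 8 (equilibrium driven by enyne conjugation and the trisubstituted alkene), after which the gold π-acid closes only the Z isomer 7 by anti 5-exo-dig O–C bond formation at the alkyne to 9, which aromatises by proton shift, while the unreactive E isomer 8 is returned through 6 by the same reversible shift so that all material funnels to the achiral furan with no stereocentre left; the closest known reaction types are the Re-oxo 1,3-transposition of allylic alcohols and the Au(I)/Ag(I) cycloisomerisation of (Z)-2-en-4-yn-1-ols to furans, which to my knowledge have not been merged on a tertiary 1-en-4-yn-3-ol.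

**Compound list**
1 | 12-bromododecanoic acid | OC(=O)CCCCCCCCCCCBr | starting material
2 | lithium acetylide–ethylenediamine complex | [Li+].[C-]#C.NCCN | starting material
3 | tetradec-13-ynoic acid | C#CCCCCCCCCCCCC(=O)O | intermediate
4 | (E)-non-3-en-2-one | CCCCC/C=C/C(C)=O | starting material
5 | lithium 14-lithiotetradec-13-ynoate (dilithio derivative of 3) | [Li+].[Li+].[C-]#CCCCCCCCCCCCC(=O)[O-] | intermediate
6 | (E)-15-hydroxy-15-methyldocos-16-en-13-ynoic acid (racemic) | CCCCC/C=C/C(C)(O)C#CCCCCCCCCCCCC(=O)O | intermediate
7 | (Z)-17-hydroxy-15-methyldocos-15-en-13-ynoic acid (racemic) | CCCCCC(O)/C=C(C)\C#CCCCCCCCCCCCC(=O)O | intermediate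
8 | (E)-17-hydroxy-15-methyldocos-15-en-13-ynoic acid (racemic) | CCCCCC(O)/C=C(C)/C#CCCCCCCCCCCCC(=O)O | intermediate
9 | (Z)-13-(3-methyl-5-pentylfuran-2(5H)-ylidene)tridecanoic acid (racemic) | CCCCCC1C=C(C)/C(O1)=C/CCCCCCCCCCCC(=O)O | intermediate
10 | 13-(3-methyl-5-pentylfuran-2-yl)tridecanoic acid | CCCCCc1cc(C)c(CCCCCCCCCCCCC(=O)O)o1 | target

**Totals**
Total step count: 3. Longest linear sequence: 3 (1 → 3 → 6 → 10).

**Steps most likely to fail** (the route has only three steps, so all are listed, most risky first)

Step 3, the proposed relay. The risks are a Meyer–Schuster shift of 6 to a dienone, gold-triggered enyne rearrangement of 6 if the transposition lags, dehydration to dienynes, and tying-up of rhenium by the free acid. The fallback uses known chemistry only; it sets out from 3 and comes back at 7, now isolated as the pure Z isomer, and through 9 at 10. Commercial hexanal and 1-propynylmagnesium bromide (THF, 0 °C) give non-2-yn-4-ol F1. Red-Al (THF, 0 °C → rt) followed by iodine at −78 °C gives (Z)-2-iodonon-2-en-4-ol F2 by hydroxyl-directed trans-hydroalumination and iodinolysis. Sonogashira coupling of F2 with 3 (PdCl2(PPh3)2, CuI, Et3N, THF, rt; the acid is carried as its ammonium salt) gives 7 with the alkyne cis to the carbinol carbon. 7 is then closed to 10 with AgNO3 on silica gel (hexane, rt) or PdI2/KI, the established cycloisomerisation of (Z)-2-en-4-yn-1-ols.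

Step 2, addition of the dilithio species to an enolisable methyl ketone. The risks are enolisation of 4 and poor solubility of 5. The fallback sets out from 3, through 5, and comes back at 10, using the enone isomer in a 1,4-mode. 5 is transmetalated with Et2AlCl (2 equiv) to diethylaluminium 14-(diethylalumanyl)tetradec-13-ynoate F3. F3 transfers its alkynyl group to the β-carbon of commercial (E)-non-2-en-4-one (Hooz-type alkynylalane conjugate addition through a six-membered transition state, open to s-cis enones). Acidic work-up gives 15-methyl-17-oxodocos-13-ynoic acid F4 (racemic). F4 is cycloisomerised to 10 with (Ph3P)AuNTf2 or Hg(OTf)2 (5-exo-dig attack of the ketone oxygen on the alkyne, then tautomerisation), so the ring-closing bond is again O–C.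

Step 1, acetylide displacement on the bromo acid. The risks are E2 elimination and incomplete conversion of the sparingly soluble carboxylate. The fallback sets out from 4 and comes back at 6, bypassing 3 by making the C14–C15 bond first. Ethynylmagnesium bromide (THF, 0 °C) adds 1,2 to 4 to give (E)-3-methyldec-4-en-1-yn-3-ol F5. n-BuLi (2 equiv) converts F5 into its O,C-dilithio derivative F6. F6 is alkylated in THF/DMPU with lithium 12-bromododecanoate F7 (from 1 and LiHMDS), giving 6 after work-up at pH 4.

**Further compounds**
F1 | step 3 | non-2-yn-4-ol (racemic) | CC#CC(O)CCCCC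
F2 | step 3 | (Z)-2-iodonon-2-en-4-ol (racemic) | C/C(I)=C/C(O)CCCCC
F3 | step 2 | diethylaluminium 14-(diethylalumanyl)tetradec-13-ynoate | CC[Al](CC)OC(=O)CCCCCCCCCCCC#C[Al](CC)CC
F4 | step 2 | 15-methyl-17-oxodocos-13-ynoic acid (racemic) | CCCCCC(=O)CC(C)C#CCCCCCCCCCCCC(=O)O
F5 | step 1 | (E)-3-methyldec-4-en-1-yn-3-ol (racemic) | CCCCC/C=C/C(C)(O)C#C
F6 | step 1 | O,C-dilithio derivative of (E)-3-methyldec-4-en-1-yn-3-ol | [Li+].[Li+].CCCCC/C=C/C(C)([O-])C#[C-]
F7 | step 1 | lithium 12-bromododecanoate | [Li+].[O-]C(=O)CCCCCCCCCCCBr
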